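## Retrosynthetic overview

1. The target is two identical benzene rings (A and A') joined C1–C1'. In each ring C2 carries CH2COCH3, C3 is the only ring C–H, and C4, C5 and C6 carry OMe. No ring is formed in the route, because both arenes come from 2,6-dimethoxyphenol.
2. Feature used: C2 has no oxygen neighbour, and electrophiles and lithium bases bypass it for C3 (ortho to the C4 OMe, para to the C6 OMe). C2 is, however, para to the oxygen on C5, and both carbons ortho to that oxygen (C4, C6) already hold OMe.
3. Last disconnections: each C=O comes from a C=CH2 (2-methylallyl as acetonyl equivalent, oxidative cleavage), and the C5/C5' OMe groups come from free phenols.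
4. Key disconnection: both C2–CH2 bonds come from the bis(2-methylallyl) ether on O5/O5' of the finished biaryl, through a twofold Claisen–Cope relay (para-Claisen).
5. The C1–C1' bond comes from oxidative dimerisation of the aryllithium generated beside OMe in MOM-protected 2,6-dimethoxyphenol. MOM is then exchanged for 2-methylallyl.

Key step: step 5

Remark on the chemistry: the SMILES holds no stereodescriptor, so the tetra-ortho-substituted C1–C1' axis is made as the racemate and no stereocentre has to be set.

Remark on locants: C1–C6 in the text are those defined above. The systematic biphenyl names of the intermediates count the ring the other way round (text C2 = name C6, text C3 = name C5, text C5 = name C3, text C6 = name C2, C4 unchanged).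

## Route

Step 1
Reactants: 1 2,6-dimethoxyphenol; 2 chloromethyl methyl ether
Product: 3 1,3-dimethoxy-2-(methoxymethoxy)benzene
Conditions: K2CO3, acetone, N2, 0 °C → rt
Reagents that add atoms: chloromethyl methyl ether (2), COCCl
Why: Williamson-type O-alkylation of the phenol by the very reactive α-chloro ether should give the MOM acetal, which tolerates n-BuLi and, being flanked by two OMe groups, has no free ortho C–H of its own to which it could steer the later metalation.

Step 2
Reactants: 3 1,3-dimethoxy-2-(methoxymethoxy)benzene (two molecules)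
Product: 5 2,2',4,4'-tetramethoxy-3,3'-bis(methoxymethoxy)biphenyl, via aryllithium 4 (not isolated)
Conditions: n-BuLi, TMEDA, THF, 0 °C; then anhydrous CuCl2, −78 °C → rt
Reagents that add atoms: none
Why: Directed ortho-metalation takes the C–H beside OMe (the two such sites are equivalent, and 1,2,3-trialkoxybenzenes are known to lithiate there), and oxidation of the aryl-metal species by divalent copper joins two aryl groups in the known oxidative homocoupling of aryllithiums, which places C1–C1' ortho to one OMe and para to the other as the target requires.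

Step 3
Reactants: 5 2,2',4,4'-tetramethoxy-3,3'-bis(methoxymethoxy)biphenyl
Product: 6 2,2',4,4'-tetramethoxybiphenyl-3,3'-diol
Conditions: HCl (cat.), MeOH, 50 °C
Reagents that add atoms: none
Why: Acid-catalysed transacetalisation turns both MOM acetals into dimethoxymethane and frees the two phenols, while the aryl methyl ethers are inert to dilute acid.

Step 4
Reactants: 6 2,2',4,4'-tetramethoxybiphenyl-3,3'-diol; 7 3-chloro-2-methylprop-1-ene
Product: 8 2,2',4,4'-tetramethoxy-3,3'-bis(2-methylallyloxy)biphenyl
Conditions: K2CO3, DMF, N2, 70 °C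
Reagents that add atoms: 3-chloro-2-methylprop-1-ene (7), CC(=C)CCl
Why: Williamson ether synthesis with an allylic chloride should alkylate only at oxygen, because both carbons ortho to each phenoxide oxygen carry OMe, just as in the routine O-allylation of 2,6-dimethoxyphenol.

Step 5
Reactants: 8 2,2',4,4'-tetramethoxy-3,3'-bis(2-methylallyloxy)biphenyl
Product: 12 2,2',4,4'-tetramethoxy-6,6'-bis(2-methylallyl)biphenyl-3,3'-diol, via ortho-dienone 9 (not isolated), via para-dienone 10 (not isolated), via monophenol 11 (not isolated)
Conditions: PhNEt2 (degassed), Ar, sealed tube, 200–210 °C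
Reagents that add atoms: none
Why: On each ring an aromatic Claisen [3,3] shift moves the 2-methylallyl group from O5 to an OMe-bearing ortho carbon (C4 as drawn in 9, C6 being the alternative), the resulting cyclohexa-2,4-dienone has no hydrogen at that carbon and cannot enolise, so a Cope [3,3] shift passes the group on to C2 (10), where transfer of the C2 hydrogen to oxygen restores the phenol; one passage gives 11 and a second one on ring A' gives 12. The closest known reaction is the para-Claisen rearrangement of allyl 2,6-dimethoxyphenyl ether to 4-allyl-2,6-dimethoxyphenol, applied here twice within one biaryl. No ring is closed, since the six-membered arrays exist only in the transition states, and no stereocentre remains, since the sp3 carbons of 9 and 10 become planar again; the C1–C1' axis gains its third and fourth ortho groups here and forms as the racemate. The selectivity needed is C2 over C3, and the substrate secures it by geometry: from either ortho carbon the second [3,3] shift can reach only the para carbon, which is also the only stop on the path that carries a hydrogen for rearomatisation. Because the group is transposed twice and has a CH2 at each end, it arrives as CH2–C(CH3)=CH2, an acetonyl group with CH2 in place of oxygen. The high-boiling tertiary amine keeps the medium free of acid, which would ionise the allylic ether or shift the alkene into conjugation, and argon shields the electron-rich phenols.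

Step 6
Reactants: 12 2,2',4,4'-tetramethoxy-6,6'-bis(2-methylallyl)biphenyl-3,3'-diol; 13 iodomethane
Product: 14 2,2',3,3',4,4'-hexamethoxy-6,6'-bis(2-methylallyl)biphenyl
Conditions: K2CO3, DMF, rt
Reagents that add atoms: iodomethane (13), CI
Why: Williamson O-methylation of the two 2,6-dimethoxyphenol-type hydroxyls completes the C4–C6 trimethoxy pattern and removes the free phenols, which periodate would otherwise oxidise in the next step.

Step 7
Reactants: 14 2,2',3,3',4,4'-hexamethoxy-6,6'-bis(2-methylallyl)biphenyl
Product: 16 1,1'-(4,4',5,5',6,6'-hexamethoxybiphenyl-2,2'-diyl)bis(propan-2-one), via bis-diol 15 (not isolated)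
Conditions: OsO4 (cat.), NaIO4, 2,6-lutidine, 1,4-dioxane–H2O (3:1), rt
Reagents that add atoms: OsO4 (catalytic oxygen carrier), O=[Os](=O)(=O)=O; NaIO4 (terminal oxygen source), [Na+].[O-]I(=O)(=O)=O; water (co-source of the glycol oxygens), O
Why: In the Lemieux–Johnson oxidation catalytic OsO4 dihydroxylates each 1,1-disubstituted alkene and periodate cleaves the glycol, so the terminal CH2 leaves as formaldehyde, the transient carbinol centres are erased and the methyl ketone remains, while the fully etherified arenes should stay untouched and 2,6-lutidine suppresses side oxidation.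

## Compound list

1 | 2,6-dimethoxyphenol | COc1cccc(OC)c1O | starting material
2 | chloromethyl methyl ether | COCCl | starting material
3 | 1,3-dimethoxy-2-(methoxymethoxy)benzene | COCOc1c(OC)cccc1OC | intermediate
4 | [2,4-dimethoxy-3-(methoxymethoxy)phenyl]lithium (not isolated) | [Li]c1ccc(OC)c(OCOC)c1OC | intermediate
5 | 2,2',4,4'-tetramethoxy-3,3'-bis(methoxymethoxy)biphenyl | COCOc1c(OC)ccc(-c2ccc(OC)c(OCOC)c2OC)c1OC | intermediate
6 | 2,2',4,4'-tetramethoxybiphenyl-3,3'-diol | COc1ccc(-c2ccc(OC)c(O)c2OC)c(OC)c1O | intermediate
7 | 3-chloro-2-methylprop-1-ene | CC(=C)CCl | starting material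
8 | 2,2',4,4'-tetramethoxy-3,3'-bis(2-methylallyloxy)biphenyl | COc1ccc(-c2ccc(OC)c(OCC(C)=C)c2OC)c(OC)c1OCC(C)=C | intermediate
9 | 2,6-dimethoxy-3-[2,4-dimethoxy-3-(2-methylallyloxy)phenyl]-6-(2-methylallyl)cyclohexa-2,4-dien-1-one (not isolated; transient sp3 centre, racemic) | O=C1C(OC)=C(c2ccc(OC)c(OCC(C)=C)c2OC)C=CC1(OC)CC(C)=C | intermediate
10 | 2,6-dimethoxy-3-[2,4-dimethoxy-3-(2-methylallyloxy)phenyl]-4-(2-methylallyl)cyclohexa-2,5-dien-1-one (not isolated; transient sp3 centre, racemic) | O=C1C(OC)=CC(CC(C)=C)C(c2ccc(OC)c(OCC(C)=C)c2OC)=C1OC | intermediate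
11 | 2,2',4,4'-tetramethoxy-6-(2-methylallyl)-3'-(2-methylallyloxy)biphenyl-3-ol (not isolated) | COc1cc(CC(C)=C)c(-c2ccc(OC)c(OCC(C)=C)c2OC)c(OC)c1O | intermediate
12 | 2,2',4,4'-tetramethoxy-6,6'-bis(2-methylallyl)biphenyl-3,3'-diol (racemic axis) | COc1cc(CC(C)=C)c(-c2c(CC(C)=C)cc(OC)c(O)c2OC)c(OC)c1O | intermediate
13 | iodomethane | CI | starting material
14 | 2,2',3,3',4,4'-hexamethoxy-6,6'-bis(2-methylallyl)biphenyl (racemic axis) | COc1cc(CC(C)=C)c(-c2c(CC(C)=C)cc(OC)c(OC)c2OC)c(OC)c1OC | intermediate
15 | 3,3'-(4,4',5,5',6,6'-hexamethoxybiphenyl-2,2'-diyl)bis(2-methylpropane-1,2-diol) (not isolated; diastereomer mixture, centres erased on cleavage) | COc1cc(CC(C)(O)CO)c(-c2c(CC(C)(O)CO)cc(OC)c(OC)c2OC)c(OC)c1OC | intermediate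
16 | 1,1'-(4,4',5,5',6,6'-hexamethoxybiphenyl-2,2'-diyl)bis(propan-2-one), CNP0079270.0 (racemic axis) | COc1cc(CC(C)=O)c(-c2c(CC(C)=O)cc(OC)c(OC)c2OC)c(OC)c1OC | target

Total step count: 7
Longest linear sequence: 7 steps (1 → 3 → 5 → 6 → 8 → 12 → 14 → 16)

## Steps most likely to fail

**Step 5.**
- What may go wrong: the second migration must deliver carbon next to an axis already flanked by three ortho groups, with both faces of ring A' shielded. It may therefore stall at the half-rearranged stage. Prolonged heating then invites cleavage of the allyl–oxygen bond, drift of the double bond into conjugation with the ring, and oxidation of the phenols.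
- Fallback (rearrange on the monomer, build the biaryl last): it sets out from 1, using 7 and 13 as in the main route, and comes back at 16.
- Compound 1 is O-alkylated with 7 (K2CO3, DMF) to 1,3-dimethoxy-2-(2-methylallyloxy)benzene F1. Its unhindered para-Claisen rearrangement (PhNEt2, 200 °C) should give 2,6-dimethoxy-4-(2-methylallyl)phenol F2.
- Methylation with 13 (K2CO3, DMF) gives 1,2,3-trimethoxy-5-(2-methylallyl)benzene F3. Lemieux–Johnson cleavage (OsO4 cat., NaIO4) then gives 1-(3,4,5-trimethoxyphenyl)propan-2-one F4.
- Electrophilic iodination (N-iodosuccinimide, CF3CO2H cat., MeCN) can enter only one of the two equivalent free positions, between OMe and the side chain. This gives 1-(2-iodo-3,4,5-trimethoxyphenyl)propan-2-one F5.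
- The ketone is masked with ethane-1,2-diol (TsOH, toluene, azeotropic removal of water) as 2-(2-iodo-3,4,5-trimethoxybenzyl)-2-methyl-1,3-dioxolane F6.
- Ullmann coupling (Cu powder, DMF, 150 °C) forms C1–C1' in 2,2'-[(4,4',5,5',6,6'-hexamethoxybiphenyl-2,2'-diyl)bis(methylene)]bis(2-methyl-1,3-dioxolane) F7. Aqueous HCl in THF then releases 16.

**Step 2.**
- What may go wrong: incomplete metalation, protonation of the aryl-metal species, or chlorine transfer from the copper salt in place of aryl–aryl bond formation.
- Fallback (cross-coupling of two differentiated halves instead of oxidative dimerisation): it sets out from 3 and comes back at 5.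
- Compound 3 is lithiated as before to 4. One portion is quenched with I2 to give 1-iodo-2,4-dimethoxy-3-(methoxymethoxy)benzene F8.
- The other portion is quenched with 2-isopropoxy-4,4,5,5-tetramethyl-1,3,2-dioxaborolane to give 2-[2,4-dimethoxy-3-(methoxymethoxy)phenyl]-4,4,5,5-tetramethyl-1,3,2-dioxaborolane F9.
- Suzuki–Miyaura coupling of the two (Pd(OAc)2, SPhos, K3PO4, toluene–H2O, 90 °C) should give 5.

**Step 7.**
- What may go wrong: slow osmylation of the second, hindered alkene, arrest at the glycol stage on one arm, or oxidative damage to the electron-rich rings.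
- Fallback (a three-carbon mask that is oxidised without C–C cleavage): it sets out from 6 and comes back at 16.
- Compound 6 is alkylated with allyl bromide (K2CO3, DMF) to 3,3'-bis(allyloxy)-2,2',4,4'-tetramethoxybiphenyl F10.
- The same twofold para-Claisen rearrangement (PhNEt2, 200–210 °C) should give 6,6'-diallyl-2,2',4,4'-tetramethoxybiphenyl-3,3'-diol F11.
- Methylation with 13 gives 6,6'-diallyl-2,2',3,3',4,4'-hexamethoxybiphenyl F12.
- Tsuji–Wacker oxidation (PdCl2 cat., CuCl, O2, DMF–H2O, rt) puts oxygen on the internal alkene carbon of both arms and delivers 16.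

## Further compounds

F1 | step 5 | 1,3-dimethoxy-2-(2-methylallyloxy)benzene | COc1cccc(OC)c1OCC(C)=C
F2 | step 5 | 2,6-dimethoxy-4-(2-methylallyl)phenol | COc1cc(CC(C)=C)cc(OC)c1O
F3 | step 5 | 1,2,3-trimethoxy-5-(2-methylallyl)benzene | COc1cc(CC(C)=C)cc(OC)c1OC
F4 | step 5 | 1-(3,4,5-trimethoxyphenyl)propan-2-one | COc1cc(CC(C)=O)cc(OC)c1OC
F5 | step 5 | 1-(2-iodo-3,4,5-trimethoxyphenyl)propan-2-one | COc1cc(CC(C)=O)c(I)c(OC)c1OC
F6 | step 5 | 2-(2-iodo-3,4,5-trimethoxybenzyl)-2-methyl-1,3-dioxolane | COc1cc(CC2(C)OCCO2)c(I)c(OC)c1OC
F7 | step 5 | 2,2'-[(4,4',5,5',6,6'-hexamethoxybiphenyl-2,2'-diyl)bis(methylene)]bis(2-methyl-1,3-dioxolane) | COc1cc(CC2(C)OCCO2)c(-c3c(CC4(C)OCCO4)cc(OC)c(OC)c3OC)c(OC)c1OC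
F8 | step 2 | 1-iodo-2,4-dimethoxy-3-(methoxymethoxy)benzene | COCOc1c(OC)ccc(I)c1OC
F9 | step 2 | 2-[2,4-dimethoxy-3-(methoxymethoxy)phenyl]-4,4,5,5-tetramethyl-1,3,2-dioxaborolane | COCOc1c(OC)ccc(B2OC(C)(C)C(C)(C)O2)c1OC
F10 | step 7 | 3,3'-bis(allyloxy)-2,2',4,4'-tetramethoxybiphenyl | COc1ccc(-c2ccc(OC)c(OCC=C)c2OC)c(OC)c1OCC=C
F11 | step 7 | 6,6'-diallyl-2,2',4,4'-tetramethoxybiphenyl-3,3'-diol | COc1cc(CC=C)c(-c2c(CC=C)cc(OC)c(O)c2OC)c(OC)c1O
F12 | step 7 | 6,6'-diallyl-2,2',3,3',4,4'-hexamethoxybiphenyl | COc1cc(CC=C)c(-c2c(CC=C)cc(OC)c(OC)c2OC)c(OC)c1OC
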